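**Plan**
- Cuts, in retrosynthetic order: the four O–benzyl bonds; O1–C8a of ring C; C3–C4 (aldol, then oxidation); C4a–C4 (formylation); the CH2–ring D bond (Friedel–Crafts benzylation); C8–CH2 (formylation, then reduction); in ring D the aryl–CO bond and the O–CH3 bond.
- Forward: ring A (from 5-bromoresorcinol) and ring D (from 2-methylphloroglucinol) are prepared separately and joined through the CH2 bridge; the C4a side chain is then built, ring C is closed last, and hydrogenolysis ends the route.
- Feature used: C8a of ring A carries bromine and lies between C8 (bridge CH2) and C4a (bearing the C4 carbonyl), so only the enolate oxygen on the phenyl-bearing C2 can reach it, through six-membered ring C; neither ring A ether oxygen (C5, C7) can become O1.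
- Stereochemistry: the target has no stereocentre; the two centres formed in the aldol step are erased by oxidation and cyclisation.

Key step: step 11

Remark: ring A atoms carry their flavone numbers (C4a, C5 to C8, C8a) from the first step on. Diketone 17 is drawn as its chelated enol, which equilibrates with the diketo form. Compounds 12 and 16 are racemic (16 as a mixture of diastereomers).

**Step 1**
Reactants: 1 5-bromobenzene-1,3-diol (5-bromoresorcinol)
Product: 2 1,3-bis(benzyloxy)-5-bromobenzene
Conditions: BnBr, K2CO3, DMF, 60 °C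
Reagents that add atoms: benzyl bromide BrCc1ccccc1
Why: Williamson ether synthesis on both phenols; benzyl is chosen because all four such ethers can be removed at the end by hydrogenolysis without touching the two methyl ethers of the target.

**Step 2**
Reactants: 2 1,3-bis(benzyloxy)-5-bromobenzene
Product: 4 2,4-bis(benzyloxy)-6-bromobenzaldehyde, via iminium chloride 3 (not isolated)
Conditions: POCl3, DMF, 0 to 85 °C; then aq. NaOAc
Reagents that add atoms: N,N-dimethylformamide CN(C)C=O; water O
Why: Vilsmeier–Haack formylation; as is known for 1-bromo-3,5-dialkoxybenzenes, the chloroiminium ion attacks the carbon para to one ether and ortho to bromine and not the carbon between the two ethers, so the future bridge carbon is placed on C8 beside the bromine-bearing C8a.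

**Step 3**
Reactants: 4 2,4-bis(benzyloxy)-6-bromobenzaldehyde
Product: 5 [2,4-bis(benzyloxy)-6-bromophenyl]methanol
Conditions: NaBH4, THF–MeOH, 0 °C
Reagents that add atoms: none
Why: Borohydride reduction of an aryl aldehyde to the benzylic alcohol, which leaves the aryl bromide and the benzyl ethers untouched.

**Step 4**
Reactants: 6 2-methylbenzene-1,3,5-triol; 7 3-phenylpropanoyl chloride
Product: 8 1-(2,4,6-trihydroxy-3-methylphenyl)-3-phenylpropan-1-one
Conditions: AlCl3, PhNO2–CH2Cl2, 0 °C to rt; then 1 M HCl
Reagents that add atoms: none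
Why: Friedel–Crafts acylation; the two free ring carbons of 6 are equivalent by symmetry, so a single regioisomer should form, and the first acyl group deactivates the ring against a second acylation.

**Step 5**
Reactants: 8 1-(2,4,6-trihydroxy-3-methylphenyl)-3-phenylpropan-1-one
Product: 9 1-(2,6-dihydroxy-4-methoxy-3-methylphenyl)-3-phenylpropan-1-one
Conditions: Me2SO4 (1.0 equiv), K2CO3 (1.1 equiv), acetone, rt
Reagents that add atoms: dimethyl sulfate COS(=O)(=O)OC
Why: Selective Williamson-type O-methylation; the hydroxyl para to the carbonyl is the most acidic and is not hydrogen-bonded to the ketone, so with one equivalent of reagent it should react ahead of the two ortho hydroxyls.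

**Step 6**
Reactants: 5 [2,4-bis(benzyloxy)-6-bromophenyl]methanol; 9 1-(2,6-dihydroxy-4-methoxy-3-methylphenyl)-3-phenylpropan-1-one
Product: 10 1-(3-{[2,4-bis(benzyloxy)-6-bromophenyl]methyl}-2,6-dihydroxy-4-methoxy-5-methylphenyl)-3-phenylpropan-1-one
Conditions: p-TsOH·H2O (10 mol %), MeCN–CH2Cl2, 0 °C to rt, slow addition of 5 to 9 (1.5 equiv)
Reagents that add atoms: none
Why: Acid-catalysed Friedel–Crafts benzylation (SN1); 5 ionises readily to a cation stabilised by its ortho and para benzyloxy groups, and the phloroglucinol-type ring of 9 has a single free carbon, between hydroxyl and methoxy, where C-alkylation forms the CH2 bridge.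

**Step 7**
Reactants: 10 1-(3-{[2,4-bis(benzyloxy)-6-bromophenyl]methyl}-2,6-dihydroxy-4-methoxy-5-methylphenyl)-3-phenylpropan-1-one
Product: 11 1-(2,6-bis(benzyloxy)-3-{[2,4-bis(benzyloxy)-6-bromophenyl]methyl}-4-methoxy-5-methylphenyl)-3-phenylpropan-1-one
Conditions: BnBr, K2CO3, n-Bu4NI (cat.), DMF, 70 °C
Reagents that add atoms: benzyl bromide BrCc1ccccc1
Why: Williamson benzylation of the two chelated ring D hydroxyls, free of competing C-alkylation because ring D is now fully substituted; it masks the hydroxyl beside the bridge, which would otherwise compete for C8a in step 11.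

**Step 8**
Reactants: 11 1-(2,6-bis(benzyloxy)-3-{[2,4-bis(benzyloxy)-6-bromophenyl]methyl}-4-methoxy-5-methylphenyl)-3-phenylpropan-1-one
Product: 13 1-(2,6-bis(benzyloxy)-3-{[4,6-bis(benzyloxy)-2-bromo-3-formylphenyl]methyl}-4-methoxy-5-methylphenyl)-3-phenylpropan-1-one, via chloro(methoxy)methyl arene 12 (not isolated)
Conditions: Cl2CHOMe, AgOSO2CF3, CH2Cl2, −78 to −40 °C; then aq. NaHCO3
Reagents that add atoms: dichloromethyl methyl ether COC(Cl)Cl; water O
Why: Rieche formylation promoted by silver triflate; the chloro(methoxy)methyl cation should substitute the ring A carbon C4a (para to the C7 ether, between bromine and the C5 ether) with the same preference as in step 2 rather than C6 between the two ethers, while ring D has no C–H, the ketone is not enolised at this temperature and benzyl ethers are known to survive these conditions.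

**Step 9**
Reactants: 13 1-(2,6-bis(benzyloxy)-3-{[4,6-bis(benzyloxy)-2-bromo-3-formylphenyl]methyl}-4-methoxy-5-methylphenyl)-3-phenylpropan-1-one; 14 2-methoxy-1-phenylethan-1-one
Product: 16 3-[4,6-bis(benzyloxy)-3-{[2,4-bis(benzyloxy)-6-methoxy-5-methyl-3-(3-phenylpropanoyl)phenyl]methyl}-2-bromophenyl]-3-hydroxy-2-methoxy-1-phenylpropan-1-one, via lithium enolate 15 (not isolated)
Conditions: 14 (1.5 equiv), LiN(i-Pr)2 (1.4 equiv), THF, −78 °C; then 13, −78 °C; aq. NH4Cl at −78 °C
Reagents that add atoms: none
Why: Aldol addition of a preformed lithium enolate to a non-enolisable aryl aldehyde forms the C3–C4 bond; the ring D ketone, shielded by two ortho benzyloxy groups, should be neither attacked nor deprotonated at −78 °C, and the two new stereocentres are formed without control because steps 10 and 11 erase them.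

**Step 10**
Reactants: 16 3-[4,6-bis(benzyloxy)-3-{[2,4-bis(benzyloxy)-6-methoxy-5-methyl-3-(3-phenylpropanoyl)phenyl]methyl}-2-bromophenyl]-3-hydroxy-2-methoxy-1-phenylpropan-1-one
Product: 17 1-[4,6-bis(benzyloxy)-3-{[2,4-bis(benzyloxy)-6-methoxy-5-methyl-3-(3-phenylpropanoyl)phenyl]methyl}-2-bromophenyl]-2-methoxy-3-phenylpropane-1,3-dione (drawn as the chelated enol)
Conditions: Dess–Martin periodinane, NaHCO3, CH2Cl2, 0 °C to rt
Reagents that add atoms: none
Why: Dess–Martin oxidation of a β-hydroxy ketone to the 1,3-diketone under buffered, non-basic conditions that avoid retro-aldol cleavage and leave the benzyl ethers and the aryl bromide intact.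

**Step 11**
Reactants: 17 1-[4,6-bis(benzyloxy)-3-{[2,4-bis(benzyloxy)-6-methoxy-5-methyl-3-(3-phenylpropanoyl)phenyl]methyl}-2-bromophenyl]-2-methoxy-3-phenylpropane-1,3-dione
Product: 19 5,7-bis(benzyloxy)-8-{[2,4-bis(benzyloxy)-6-methoxy-5-methyl-3-(3-phenylpropanoyl)phenyl]methyl}-3-methoxy-2-phenyl-4H-chromen-4-one, via potassium enolate 18 (not isolated)
Conditions: CuI (10 mol %), 1,10-phenanthroline (20 mol %), K2CO3 (2 equiv), DMF, 100 °C, Ar
Reagents that add atoms: none
Why: Carbonate converts the diketone into its potassium enolate, which binds monovalent copper through oxygen; the C8a–Br bond, held beside the chelate by the C4 carbonyl, adds oxidatively, and C–O reductive elimination from trivalent copper forms O1–C8a, with a copper-free addition–elimination at this carbonyl-activated carbon as a second path to the same product. The closest known reaction is the Ullmann-type CuI/K2CO3 cyclisation of 1-(2-bromoaryl)-1,3-diketones to flavones, which also accepts 2-substituted diketones and then gives 3-substituted chromones. Ring C closes as a six-membered ring by attack of the enolate oxygen of the phenyl-bearing carbon on the aryl carbon, a 6-exo closure onto an sp2 centre with the departing bromide outside the ring. No stereocentre is formed, and the labile methoxy-bearing carbon of the diketone becomes the sp2 carbon C3. The step needs O1 on the carbon next to the bridge and O- rather than C-arylation: bromine was fixed on C8a beside C8 in step 2, so neither ring A ether oxygen can become O1, and closure through the central carbon or the other enolate oxygen would require a four-membered ring. Benzylation of the ring D hydroxyl ortho to the bridge in step 7 removes the only other nucleophile that could reach C8a, where it would close a xanthene.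

**Step 12**
Reactants: 19 5,7-bis(benzyloxy)-8-{[2,4-bis(benzyloxy)-6-methoxy-5-methyl-3-(3-phenylpropanoyl)phenyl]methyl}-3-methoxy-2-phenyl-4H-chromen-4-one
Product: 20 5,7-dihydroxy-8-{[2,4-dihydroxy-6-methoxy-5-methyl-3-(3-phenylpropanoyl)phenyl]methyl}-3-methoxy-2-phenyl-4H-chromen-4-one (target)
Conditions: H2 (1 atm), 10% Pd/C, EtOAc–MeOH, rt
Reagents that add atoms: none
Why: Catalytic hydrogenolysis of the four aryl benzyl ethers; the tetrasubstituted C2=C3 bond of the 3-methoxyflavone, the two hydrogen-bonded aryl ketones and the diarylmethane should not be reduced at 1 atm and room temperature if the reaction is stopped when hydrogen uptake ends.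

**Compound list**
1 | 5-bromobenzene-1,3-diol (5-bromoresorcinol) | Oc1cc(O)cc(Br)c1 | starting material
2 | 1,3-bis(benzyloxy)-5-bromobenzene | Brc1cc(OCc2ccccc2)cc(OCc2ccccc2)c1 | intermediate
3 | {[2,4-bis(benzyloxy)-6-bromophenyl]methylidene}dimethyliminium chloride | C[N+](C)=Cc1c(Br)cc(OCc2ccccc2)cc1OCc1ccccc1.[Cl-] | intermediate (not isolated)
4 | 2,4-bis(benzyloxy)-6-bromobenzaldehyde | O=Cc1c(Br)cc(OCc2ccccc2)cc1OCc1ccccc1 | intermediate
5 | [2,4-bis(benzyloxy)-6-bromophenyl]methanol | OCc1c(Br)cc(OCc2ccccc2)cc1OCc1ccccc1 | intermediate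
6 | 2-methylbenzene-1,3,5-triol | Cc1c(O)cc(O)cc1O | starting material
7 | 3-phenylpropanoyl chloride | O=C(Cl)CCc1ccccc1 | starting material
8 | 1-(2,4,6-trihydroxy-3-methylphenyl)-3-phenylpropan-1-one | Cc1c(O)cc(O)c(C(=O)CCc2ccccc2)c1O | intermediate
9 | 1-(2,6-dihydroxy-4-methoxy-3-methylphenyl)-3-phenylpropan-1-one | COc1cc(O)c(C(=O)CCc2ccccc2)c(O)c1C | intermediate
10 | 1-(3-{[2,4-bis(benzyloxy)-6-bromophenyl]methyl}-2,6-dihydroxy-4-methoxy-5-methylphenyl)-3-phenylpropan-1-one | COc1c(C)c(O)c(C(=O)CCc2ccccc2)c(O)c1Cc1c(Br)cc(OCc2ccccc2)cc1OCc1ccccc1 | intermediate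
11 | 1-(2,6-bis(benzyloxy)-3-{[2,4-bis(benzyloxy)-6-bromophenyl]methyl}-4-methoxy-5-methylphenyl)-3-phenylpropan-1-one | COc1c(C)c(OCc2ccccc2)c(C(=O)CCc2ccccc2)c(OCc2ccccc2)c1Cc1c(Br)cc(OCc2ccccc2)cc1OCc1ccccc1 | intermediate
12 | 1-(2,6-bis(benzyloxy)-3-{[4,6-bis(benzyloxy)-2-bromo-3-(chloro(methoxy)methyl)phenyl]methyl}-4-methoxy-5-methylphenyl)-3-phenylpropan-1-one (racemic) | COc1c(C)c(OCc2ccccc2)c(C(=O)CCc2ccccc2)c(OCc2ccccc2)c1Cc1c(Br)c(C(Cl)OC)c(OCc2ccccc2)cc1OCc1ccccc1 | intermediate (not isolated)
13 | 1-(2,6-bis(benzyloxy)-3-{[4,6-bis(benzyloxy)-2-bromo-3-formylphenyl]methyl}-4-methoxy-5-methylphenyl)-3-phenylpropan-1-one | COc1c(C)c(OCc2ccccc2)c(C(=O)CCc2ccccc2)c(OCc2ccccc2)c1Cc1c(Br)c(C=O)c(OCc2ccccc2)cc1OCc1ccccc1 | intermediate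
14 | 2-methoxy-1-phenylethan-1-one | COCC(=O)c1ccccc1 | starting material
15 | lithium (Z)-2-methoxy-1-phenylethen-1-olate | [Li+].[O-]/C(=C\OC)c1ccccc1 | intermediate (not isolated)
16 | 3-[4,6-bis(benzyloxy)-3-{[2,4-bis(benzyloxy)-6-methoxy-5-methyl-3-(3-phenylpropanoyl)phenyl]methyl}-2-bromophenyl]-3-hydroxy-2-methoxy-1-phenylpropan-1-one (racemic, mixture of diastereomers) | COc1c(C)c(OCc2ccccc2)c(C(=O)CCc2ccccc2)c(OCc2ccccc2)c1Cc1c(Br)c(C(O)C(OC)C(=O)c2ccccc2)c(OCc2ccccc2)cc1OCc1ccccc1 | intermediate
17 | 1-[4,6-bis(benzyloxy)-3-{[2,4-bis(benzyloxy)-6-methoxy-5-methyl-3-(3-phenylpropanoyl)phenyl]methyl}-2-bromophenyl]-2-methoxy-3-phenylpropane-1,3-dione, drawn as its chelated (E)-enol | COc1c(C)c(OCc2ccccc2)c(C(=O)CCc2ccccc2)c(OCc2ccccc2)c1Cc1c(Br)c(C(=O)/C(OC)=C(\O)c2ccccc2)c(OCc2ccccc2)cc1OCc1ccccc1 | intermediate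
18 | potassium enolate of 17 | [K+].COc1c(C)c(OCc2ccccc2)c(C(=O)CCc2ccccc2)c(OCc2ccccc2)c1Cc1c(Br)c(C(=O)/C(OC)=C(\[O-])c2ccccc2)c(OCc2ccccc2)cc1OCc1ccccc1 | intermediate (not isolated)
19 | 5,7-bis(benzyloxy)-8-{[2,4-bis(benzyloxy)-6-methoxy-5-methyl-3-(3-phenylpropanoyl)phenyl]methyl}-3-methoxy-2-phenyl-4H-chromen-4-one | COc1c(C)c(OCc2ccccc2)c(C(=O)CCc2ccccc2)c(OCc2ccccc2)c1Cc1c(OCc2ccccc2)cc(OCc2ccccc2)c2c(=O)c(OC)c(-c3ccccc3)oc12 | intermediate
20 | 5,7-dihydroxy-8-{[2,4-dihydroxy-6-methoxy-5-methyl-3-(3-phenylpropanoyl)phenyl]methyl}-3-methoxy-2-phenyl-4H-chromen-4-one | COc1c(C)c(O)c(C(=O)CCc2ccccc2)c(O)c1Cc1c(O)cc(O)c2c(=O)c(OC)c(-c3ccccc3)oc12 | target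

**Step count**
Total: 12 steps. Longest linear sequence: 10 steps (1, 2, 3, 6, 7, 8, 9, 10, 11, 12) from 5-bromoresorcinol; the ring D branch adds steps 4 and 5.

**Steps most likely to fail**

Step 8 (formylation of 11). The triflic acid released as ring A is substituted may strip benzyl ethers or cleave the electron-rich diarylmethane by ipso attack on ring D before the crowded C4a–H has reacted. The fallback sets out from 11 and returns at 13. Iodination with N-iodosuccinimide and a catalytic amount of CF3CO2H in MeCN at 0 °C follows the same para-alkoxy preference but generates no strong acid, and should give the aryl iodide 1-(2,6-bis(benzyloxy)-3-{[4,6-bis(benzyloxy)-2-bromo-3-iodophenyl]methyl}-4-methoxy-5-methylphenyl)-3-phenylpropan-1-one F1. Iodine–magnesium exchange with i-PrMgCl·LiCl in THF at −40 °C is faster at C–I than at the neighbouring C–Br and too cold for the shielded ring D ketone to react; it should give the arylmagnesium chloride F2 (not isolated), which DMF converts into aldehyde 13.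

Step 6 (bridge formation). The cation from 5 may alkylate the open ring carbon beside bromine of a second molecule of 5 and oligomerise faster than it finds the one free carbon of 9. The fallback sets out from 5 (with 9) and returns at 13, replacing steps 6 to 8. Alcohol 5 is first iodinated (N-iodosuccinimide, MeCN, 0 °C) to [4,6-bis(benzyloxy)-2-bromo-3-iodophenyl]methanol F3, in which that nucleophilic carbon is blocked. The same acid-catalysed benzylation of 9 with F3 should then give the iodinated bis-phenol 1-(3-{[4,6-bis(benzyloxy)-2-bromo-3-iodophenyl]methyl}-2,6-dihydroxy-4-methoxy-5-methylphenyl)-3-phenylpropan-1-one F4. Benzylation as in step 7 leads to the aryl iodide F1, and exchange to the arylmagnesium chloride F2 followed by DMF, as described for step 8, reaches 13.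

Step 5 (mono-methylation). Methylation may spread to the hydroxyls flanking the carbonyl or run on to di-ethers, so that the para ether is not obtained cleanly. The fallback sets out from 8 and returns at 9. Exhaustive methylation (excess dimethyl sulfate, K2CO3, acetone, reflux) gives 1-(2,4,6-trimethoxy-3-methylphenyl)-3-phenylpropan-1-one F5. BBr3 (2.2 equiv, CH2Cl2, −78 to 0 °C) then removes the two ortho methyl groups: boron chelated to the carbonyl cleaves the ethers it can reach, and the para ether, which cannot chelate, is kept.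

**Further compounds**
F1 | step 8 | 1-(2,6-bis(benzyloxy)-3-{[4,6-bis(benzyloxy)-2-bromo-3-iodophenyl]methyl}-4-methoxy-5-methylphenyl)-3-phenylpropan-1-one | COc1c(C)c(OCc2ccccc2)c(C(=O)CCc2ccccc2)c(OCc2ccccc2)c1Cc1c(Br)c(I)c(OCc2ccccc2)cc1OCc1ccccc1
F2 | step 8 | arylmagnesium chloride from F1 (magnesium at C4a, not isolated) | COc1c(C)c(OCc2ccccc2)c(C(=O)CCc2ccccc2)c(OCc2ccccc2)c1Cc1c(Br)c([Mg]Cl)c(OCc2ccccc2)cc1OCc1ccccc1
F3 | step 6 | [4,6-bis(benzyloxy)-2-bromo-3-iodophenyl]methanol | OCc1c(Br)c(I)c(OCc2ccccc2)cc1OCc1ccccc1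
F4 | step 6 | 1-(3-{[4,6-bis(benzyloxy)-2-bromo-3-iodophenyl]methyl}-2,6-dihydroxy-4-methoxy-5-methylphenyl)-3-phenylpropan-1-one | COc1c(C)c(O)c(C(=O)CCc2ccccc2)c(O)c1Cc1c(Br)c(I)c(OCc2ccccc2)cc1OCc1ccccc1
F5 | step 5 | 1-(2,4,6-trimethoxy-3-methylphenyl)-3-phenylpropan-1-one | COc1cc(OC)c(C(=O)CCc2ccccc2)c(OC)c1C
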